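The chroman is opened at the O1–C8a bond. Everything from C4 through C3 and the quaternary C2 (with its methyl group) out along the side chain to the E-configured trisubstituted double bond maps onto the ten carbons of (S)-linalool, whose carbinol oxygen is O1. One palladium-catalysed etherification joins this tertiary alcohol to the adjacent aryl bromide and closes the pyran ring without breaking the C2–O bond, so the stereocentre arrives intact. The precursor (21) is an open-chain bromoarene tertiary alcohol already carrying the complete side chain, the silylated trans ring A (from a titanocene-mediated cyclisation of an epoxyneryl ester) and the phenol as its methoxymethyl ether.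

Key step: step 13

Assumption: commercial (S)-(+)-linalool is taken at high enantiomeric purity (enriched before step 4 if the lot requires it), since its carbinol centre becomes C2 (S) unchanged; the target is read as 2S with a trans (1R,3R) ring A, which is why ring A is built from the Z (neryl) series.

**Fragment 1: bromo-iodoarene**

Step 1
Reactants: 1 4-amino-3-methylphenol
Product: 3 4-(methoxymethoxy)-2-methylaniline, via sodium 4-amino-3-methylphenoxide 2 (not isolated)
Conditions: NaH (1.05 equiv), DMF, 0 °C; then MOMCl (1.0 equiv), 0 °C to rt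
Reagents that add atoms: chloromethyl methyl ether (MOMCl), COCCl
Why: Williamson-type O-alkylation, in which NaH removes only the phenolic proton and the phenoxide 2 should outcompete the neutral aniline nitrogen for the single equivalent of MOMCl.

Step 2
Reactants: 3 4-(methoxymethoxy)-2-methylaniline
Product: 4 2-iodo-4-(methoxymethoxy)-6-methylaniline
Conditions: NIS (1.05 equiv), MeCN, 0 °C to rt, dark
Reagents that add atoms: N-iodosuccinimide, O=C1CCC(=O)N1I
Why: electrophilic aromatic iodination steered by the amino group to its only free ortho position, the para site being held by the acetal oxygen and the other ortho site by methyl.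

Step 3
Reactants: 4 2-iodo-4-(methoxymethoxy)-6-methylaniline
Product: 6 2-bromo-1-iodo-5-(methoxymethoxy)-3-methylbenzene, via arenediazonium bromide 5 (not isolated)
Conditions: t-BuONO (1.5 equiv), CuBr2 (1.2 equiv), MeCN, 0 °C to rt
Reagents that add atoms: CuBr2, [Cu+2].[Br-].[Br-]
Why: non-aqueous Sandmeyer bromination, in which the alkyl nitrite diazotises the aniline and copper-mediated bromodediazoniation replaces nitrogen at the same carbon, so bromine ends up between iodine and methyl while the neutral medium spares the acid-labile acetal.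

**Fragment 2: linalool-derived allylic bromide**

Step 4
Reactants: 7 (S)-linalool; 6 2-bromo-1-iodo-5-(methoxymethoxy)-3-methylbenzene
Product: 9 (3S)-1-[2-bromo-5-(methoxymethoxy)-3-methylphenyl]-3,7-dimethyloct-6-en-3-ol, via B-alkyl-9-BBN adduct 8 (not isolated)
Conditions: 7 (1.3 equiv), 9-BBN (0.5 M in THF, 2.0 equiv), THF, 0 °C to rt; then 3 M aq. K3PO4 (3 equiv), 6 (1.0 equiv), PdCl2(dppf) (5 mol%), DMF, rt to 45 °C
Reagents that add atoms: none
Why: anti-Markovnikov hydroboration of the monosubstituted vinyl group (the only other olefin is trisubstituted and far slower) followed by B-alkyl Suzuki–Miyaura coupling at the C–I bond, which undergoes oxidative addition much faster than the C–Br bond; the arene is attached at this early stage because 9-BBN would not distinguish the vinyl group from the 1,1-disubstituted exocyclic olefin of ring A, and the carbinol centre is untouched.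

Step 5
Reactants: 9 bromoarene alcohol
Product: 11 (2E,6S)-8-[2-bromo-5-(methoxymethoxy)-3-methylphenyl]-2,6-dimethyloct-2-ene-1,6-diol, via over-oxidised enal 10 (not isolated)
Conditions: SeO2 (0.3 equiv), t-BuOOH (5.5 M in decane, 3 equiv), salicylic acid (0.1 equiv), CH2Cl2, rt; then NaBH4, MeOH, 0 °C
Reagents that add atoms: tert-butyl hydroperoxide, CC(C)(C)OO (terminal oxidant); SeO2, O=[Se]=O (catalytic carrier of the oxygen atom)
Why: allylic oxidation by SeO2 (ene reaction, then [2,3]-sigmatropic shift of the allylseleninic acid) attacks the methyl group trans to the chain of a gem-dimethyl trisubstituted olefin, which fixes the E geometry, and NaBH4 returns any enal 10 to the alcohol.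

Step 6
Reactants: 11 allylic diol
Product: 12 (3S,6E)-8-bromo-1-[2-bromo-5-(methoxymethoxy)-3-methylphenyl]-3,7-dimethyloct-6-en-3-ol
Conditions: CBr4 (1.15 equiv), PPh3 (1.2 equiv), CH2Cl2, −20 to 0 °C; used at once
Reagents that add atoms: carbon tetrabromide, BrC(Br)(Br)Br
Why: Appel reaction, in which the primary allylic alcohol is displaced by bromide (SN2, no allylic shift at low temperature) while the tertiary alcohol cannot be substituted under these conditions.

**Fragment 3: ring A**

Step 7
Reactants: 13 neryl acetate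
Product: 14 (2Z)-5-[(2R)-3,3-dimethyloxiran-2-yl]-3-methylpent-2-en-1-yl acetate
Conditions: D-fructose-derived ketone catalyst 1,2:4,5-di-O-isopropylidene-β-D-erythro-2,3-hexodiulo-2,6-pyranose (0.3 equiv), Oxone (2KHSO5·KHSO4·K2SO4, 1.4 equiv), K2CO3, Bu4NHSO4 (cat.), MeCN/dimethoxymethane/aq. Na2B4O7 buffer, 0 °C
Reagents that add atoms: potassium peroxymonosulfate (KHSO5), [K+].[O-]S(=O)(=O)OO
Why: Shi epoxidation, in which the chiral dioxirane formed from the ketone and KHSO5 transfers oxygen through a spiro transition state to one face of the electron-rich 6,7-olefin (the 2,3-olefin is deactivated by the allylic acetate), setting the R epoxide carbon that becomes the ring-A carbinol.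

Step 8
Reactants: 14 (R)-epoxyneryl acetate
Product: 15 [(1R,3R)-3-hydroxy-2,2-dimethyl-6-methylidenecyclohexyl]methyl acetate
Conditions: Cp2TiCl2 (2.2 equiv), Mn dust (8 equiv), degassed THF, rt, slow addition of 14 to the green Cp2TiCl solution; dilute aq. HCl work-up
Reagents that add atoms: none
Why: titanocene-mediated radical epoxypolyene cyclisation, in which Cp2TiCl (trivalent titanium) opens the epoxide to the tertiary radical with the C–O centre intact, 6-endo closure onto the Z-olefin through a chair with the titanoxy group equatorial forces the Z-placed acetoxymethyl group axial and so sets the new CH centre as R, trans to oxygen, and trapping of the new tertiary radical by a second Cp2TiCl followed by beta-hydride loss from the methyl group leaves the exocyclic methylene.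

Step 9
Reactants: 15 trans hydroxy acetate
Product: 16 [(1R,3R)-3-{[tert-butyl(dimethyl)silyl]oxy}-2,2-dimethyl-6-methylidenecyclohexyl]methyl acetate
Conditions: TBSOTf (1.3 equiv), 2,6-lutidine (2 equiv), CH2Cl2, −40 to 0 °C
Reagents that add atoms: tert-butyldimethylsilyl trifluoromethanesulfonate, CC(C)(C)[Si](C)(C)OS(=O)(=O)C(F)(F)F
Why: silylation of the hindered neopentylic secondary alcohol by the highly electrophilic silyl triflate, which keeps this oxygen off magnesium and palladium in later steps.

Step 10
Reactants: 16 silyl ether acetate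
Product: 17 [(1R,3R)-3-{[tert-butyl(dimethyl)silyl]oxy}-2,2-dimethyl-6-methylidenecyclohexyl]methanol
Conditions: K2CO3 (0.2 equiv), MeOH, rt
Reagents that add atoms: none
Why: base-catalysed methanolysis (transesterification) removes the primary acetate without touching the silyl ether or the olefin.

Step 11
Reactants: 17 ring-A alcohol
Product: 18 {[(1R,3R)-3-(bromomethyl)-2,2-dimethyl-4-methylidenecyclohexyl]oxy}(tert-butyl)dimethylsilane
Conditions: CBr4 (1.3 equiv), PPh3 (1.4 equiv), imidazole (0.5 equiv), CH2Cl2, 0 °C to rt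
Reagents that add atoms: carbon tetrabromide, BrC(Br)(Br)Br
Why: Appel reaction at the primary CH2OH (SN2), giving the bromide needed for Grignard formation without acid that could move the exocyclic double bond.

**Union, key step and end game**

Step 12
Reactants: 18 ring-A bromide; 12 allylic bromide
Product: 21 (3S,6E)-1-[2-bromo-5-(methoxymethoxy)-3-methylphenyl]-9-[(1R,3R)-3-{[tert-butyl(dimethyl)silyl]oxy}-2,2-dimethyl-6-methylidenecyclohexyl]-3,7-dimethylnon-6-en-3-ol, via chloromagnesium alkoxide 19 (not isolated), via ring-A Grignard reagent 20 (not isolated)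
Conditions: 12, i-PrMgCl (1.0 equiv), THF, −78 °C (gives 19); separately 18 (1.5 equiv), Mg turnings (iodine-activated), THF, 35 °C (gives 20); 20 and Li2CuCl4 (5 mol%) added to 19 at −78 °C, then to 0 °C; aq. NH4Cl
Reagents that add atoms: none
Why: copper-catalysed sp3–sp3 coupling of a primary alkyl Grignard reagent with a primary allylic bromide, in which the cuprate formed in THF substitutes at the unhindered CH2 terminus with the E olefin retained, the bulky beta-branched nucleophile disfavours attack at the gamma carbon, the pre-formed alkoxide 19 protects the reagent from protonation, and the hindered aryl bromide and the acetal are inert to organomagnesium and organocopper species below 0 °C (a reductive desulfonylation, which an aryl bromide might not survive, is thereby avoided); no stereocentre is formed.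

Step 13
Reactants: 21 bromoarene tertiary alcohol
Product: 22 tert-butyl({(1R,3R)-3-[(3E)-6-[(2S)-6-(methoxymethoxy)-2,8-dimethyl-3,4-dihydro-2H-chromen-2-yl]-3-methylhex-3-en-1-yl]-2,2-dimethyl-4-methylidenecyclohexyl}oxy)dimethylsilane
Conditions: Pd(OAc)2 (5 mol%), racemic 2-(di-tert-butylphosphino)-1,1'-binaphthyl (6 mol%), Cs2CO3 (1.5 equiv), toluene, 80 °C, argon
Reagents that add atoms: none
Why: Zerovalent palladium, formed in the flask from Pd(OAc)2 and the phosphine, inserts into the C–Br bond of 21, Cs2CO3 turns the neighbouring tertiary hydroxyl into a palladium-bound alkoxide, and C–O reductive elimination forms the O1–C8a bond. The closest known reaction type is the Buchwald–Hartwig-type intramolecular etherification of aryl bromides with tertiary alcohols. The six-membered pyran ring closes by reductive elimination from a seven-membered aryl(alkoxo)palladium chelate, formally a 6-exo attack of the tethered oxygen on the ipso carbon. No stereocentre is created: the carbinol C–O bond is never broken, so C2 keeps the S configuration delivered by linalool. The step needs chemoselectivity for C–O reductive elimination over hydrodebromination, which is secured because the tertiary alkoxide offers no carbinol C–H for beta-hydride elimination, the bulky electron-rich ligand speeds reductive elimination at the doubly ortho-substituted arylpalladium, and the other two oxygens are masked as silyl ether and acetal. Site selectivity is built in, since the single bromide sits between the tether and the methyl group that becomes the C8 methyl.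

Step 14
Reactants: 22 protected chroman
Product: 23 (1R,3R)-3-[(3E)-6-[(2S)-6-(methoxymethoxy)-2,8-dimethyl-3,4-dihydro-2H-chromen-2-yl]-3-methylhex-3-en-1-yl]-2,2-dimethyl-4-methylidenecyclohexan-1-ol
Conditions: TBAF (3 equiv), THF, 50 °C
Reagents that add atoms: none
Why: fluoride-induced cleavage of the Si–O bond frees the ring-A alcohol while the phenol stays masked, so no air-sensitive phenoxide meets the basic fluoride.

Step 15
Reactants: 23 methoxymethyl ether
Product: 24 (2S)-2-{(3E)-6-[(1R,3R)-3-hydroxy-2,2-dimethyl-6-methylidenecyclohexyl]-4-methylhex-3-en-1-yl}-2,8-dimethyl-3,4-dihydro-2H-chromen-6-ol (target)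
Conditions: HCl (2 M in MeOH, 5 equiv), MeOH/THF, 0 °C to rt, argon
Reagents that add atoms: none
Why: acid-catalysed transacetalisation in methanol cleaves the aryl methoxymethyl ether through its oxocarbenium ion under conditions mild enough to leave the exocyclic and trisubstituted olefins in place.

**Compound list**

1 | 4-amino-3-methylphenol | Cc1cc(O)ccc1N | starting material
2 | sodium 4-amino-3-methylphenoxide | Cc1cc([O-])ccc1N.[Na+] | intermediate
3 | 4-(methoxymethoxy)-2-methylaniline | Cc1cc(OCOC)ccc1N | intermediate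
4 | 2-iodo-4-(methoxymethoxy)-6-methylaniline | Cc1cc(OCOC)cc(I)c1N | intermediate
5 | 2-iodo-4-(methoxymethoxy)-6-methylbenzenediazonium bromide | Cc1cc(OCOC)cc(I)c1[N+]#N.[Br-] | intermediate
6 | 2-bromo-1-iodo-5-(methoxymethoxy)-3-methylbenzene | Cc1cc(OCOC)cc(I)c1Br | intermediate
7 | (S)-linalool, (3S)-3,7-dimethylocta-1,6-dien-3-ol | CC(C)=CCC[C@](C)(O)C=C | starting material
8 | (3R)-1-(9-borabicyclo[3.3.1]nonan-9-yl)-3,7-dimethyloct-6-en-3-ol (same spatial arrangement as 7) | CC(C)=CCC[C@](C)(O)CCB1C2CCCC1CCC2 | intermediate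
9 | (3S)-1-[2-bromo-5-(methoxymethoxy)-3-methylphenyl]-3,7-dimethyloct-6-en-3-ol | CC(C)=CCC[C@](C)(O)CCc1cc(OCOC)cc(C)c1Br | intermediate
10 | (2E,6S)-8-[2-bromo-5-(methoxymethoxy)-3-methylphenyl]-6-hydroxy-2,6-dimethyloct-2-enal | O=C/C(C)=C/CC[C@](C)(O)CCc1cc(OCOC)cc(C)c1Br | intermediate
11 | (2E,6S)-8-[2-bromo-5-(methoxymethoxy)-3-methylphenyl]-2,6-dimethyloct-2-ene-1,6-diol | OC/C(C)=C/CC[C@](C)(O)CCc1cc(OCOC)cc(C)c1Br | intermediate
12 | (3S,6E)-8-bromo-1-[2-bromo-5-(methoxymethoxy)-3-methylphenyl]-3,7-dimethyloct-6-en-3-ol | BrC/C(C)=C/CC[C@](C)(O)CCc1cc(OCOC)cc(C)c1Br | intermediate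
13 | neryl acetate, (2Z)-3,7-dimethylocta-2,6-dien-1-yl acetate | CC(C)=CCC/C(C)=C\COC(C)=O | starting material
14 | (2Z)-5-[(2R)-3,3-dimethyloxiran-2-yl]-3-methylpent-2-en-1-yl acetate | CC1(C)O[C@@H]1CC/C(C)=C\COC(C)=O | intermediate
15 | [(1R,3R)-3-hydroxy-2,2-dimethyl-6-methylidenecyclohexyl]methyl acetate (hydroxyl and acetoxymethyl trans) | C=C1CC[C@@H](O)C(C)(C)[C@@H]1COC(C)=O | intermediate
16 | [(1R,3R)-3-{[tert-butyl(dimethyl)silyl]oxy}-2,2-dimethyl-6-methylidenecyclohexyl]methyl acetate | C=C1CC[C@@H](O[Si](C)(C)C(C)(C)C)C(C)(C)[C@@H]1COC(C)=O | intermediate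
17 | [(1R,3R)-3-{[tert-butyl(dimethyl)silyl]oxy}-2,2-dimethyl-6-methylidenecyclohexyl]methanol | C=C1CC[C@@H](O[Si](C)(C)C(C)(C)C)C(C)(C)[C@@H]1CO | intermediate
18 | {[(1R,3R)-3-(bromomethyl)-2,2-dimethyl-4-methylidenecyclohexyl]oxy}(tert-butyl)dimethylsilane | C=C1CC[C@@H](O[Si](C)(C)C(C)(C)C)C(C)(C)[C@@H]1CBr | intermediate
19 | chloromagnesium alkoxide of 12 | BrC/C(C)=C/CC[C@](C)(O[Mg]Cl)CCc1cc(OCOC)cc(C)c1Br | intermediate
20 | {[(1R,3R)-3-{[tert-butyl(dimethyl)silyl]oxy}-2,2-dimethyl-6-methylidenecyclohexyl]methyl}magnesium bromide | C=C1CC[C@@H](O[Si](C)(C)C(C)(C)C)C(C)(C)[C@@H]1C[Mg]Br | intermediate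
21 | (3S,6E)-1-[2-bromo-5-(methoxymethoxy)-3-methylphenyl]-9-[(1R,3R)-3-{[tert-butyl(dimethyl)silyl]oxy}-2,2-dimethyl-6-methylidenecyclohexyl]-3,7-dimethylnon-6-en-3-ol | C=C1CC[C@@H](O[Si](C)(C)C(C)(C)C)C(C)(C)[C@@H]1CC/C(C)=C/CC[C@](C)(O)CCc1cc(OCOC)cc(C)c1Br | intermediate
22 | tert-butyl({(1R,3R)-3-[(3E)-6-[(2S)-6-(methoxymethoxy)-2,8-dimethyl-3,4-dihydro-2H-chromen-2-yl]-3-methylhex-3-en-1-yl]-2,2-dimethyl-4-methylidenecyclohexyl}oxy)dimethylsilane | C=C1CC[C@@H](O[Si](C)(C)C(C)(C)C)C(C)(C)[C@@H]1CC/C(C)=C/CC[C@@]1(C)CCc2cc(OCOC)cc(C)c2O1 | intermediate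
23 | (1R,3R)-3-[(3E)-6-[(2S)-6-(methoxymethoxy)-2,8-dimethyl-3,4-dihydro-2H-chromen-2-yl]-3-methylhex-3-en-1-yl]-2,2-dimethyl-4-methylidenecyclohexan-1-ol | C=C1CC[C@@H](O)C(C)(C)[C@@H]1CC/C(C)=C/CC[C@@]1(C)CCc2cc(OCOC)cc(C)c2O1 | intermediate
24 | (2S)-2-{(3E)-6-[(1R,3R)-3-hydroxy-2,2-dimethyl-6-methylidenecyclohexyl]-4-methylhex-3-en-1-yl}-2,8-dimethyl-3,4-dihydro-2H-chromen-6-ol | C=C1CC[C@@H](O)C(C)(C)[C@@H]1CC/C(C)=C/CC[C@@]1(C)CCc2cc(O)cc(C)c2O1 | target
25 | geranyl acetate, (2E)-3,7-dimethylocta-2,6-dien-1-yl acetate (enters only in the fallback to step 8) | CC(C)=CCC/C(C)=C/COC(C)=O | starting material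

**Step count and risks**

Total step count: 15. Longest linear sequence: 10 steps (steps 1–6, then 12–15).

Steps most likely to fail:

1. Step 13. Oxidative addition at the doubly ortho-substituted C–Br bond may be so slow that hydrodebromination and thermal degradation of the polyene take over. The fallback moves the ring closure to a substrate that tolerates forcing; it sets out from 9 and comes back at 22. Bromo alcohol 9 is cyclised either under forced conditions of step 13 or by an Ullmann-type closure (CuI, 3,4,7,8-tetramethyl-1,10-phenanthroline, Cs2CO3, toluene, 110 °C) to the prenyl chroman (2S)-6-(methoxymethoxy)-2,8-dimethyl-2-(4-methylpent-3-en-1-yl)-3,4-dihydro-2H-chromene F1. Oxidation of its E-methyl group with catalytic SeO2 and t-BuOOH gives (2E)-5-[(2S)-6-(methoxymethoxy)-2,8-dimethyl-3,4-dihydro-2H-chromen-2-yl]-2-methylpent-2-en-1-ol F2. The Appel reaction of step 6 gives the allylic bromide (2S)-2-[(3E)-5-bromo-4-methylpent-3-en-1-yl]-6-(methoxymethoxy)-2,8-dimethyl-3,4-dihydro-2H-chromene F3. Copper-catalysed coupling of F3 with Grignard reagent 20 (Li2CuCl4, THF, −78 to 0 °C), now with neither a free hydroxyl nor an aryl bromide in the electrophile, gives 22.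

2. Step 12. The Grignard reagent may be lost to protonation or homocoupling, substitution may occur at the gamma carbon with allylic transposition, or the bromo alkoxide may close to a tetrahydrofuran. The fallback makes the bond with a soft sulfone-stabilised carbanion and removes the sulfonyl group only after the aryl bromide has been consumed; it sets out from 18 and comes back at 22. Bromide 18 and PhSO2Na (DMF, 70 °C) give tert-butyl{[(1R,3R)-2,2-dimethyl-4-methylidene-3-(phenylsulfonylmethyl)cyclohexyl]oxy}dimethylsilane F4. Deprotonation (n-BuLi, THF, −78 °C) and alkylation with bromide 12, used as its alkoxide 19, give (3S,6E)-1-[2-bromo-5-(methoxymethoxy)-3-methylphenyl]-9-[(1R,3R)-3-{[tert-butyl(dimethyl)silyl]oxy}-2,2-dimethyl-6-methylidenecyclohexyl]-3,7-dimethyl-9-(phenylsulfonyl)non-6-en-3-ol F5 (both epimers at the sulfonyl carbon). F5 is cyclised under the conditions of step 13 to the 1-(phenylsulfonyl) derivative of 22 F6. Sodium amalgam (Na/Hg, 6% Na), Na2HPO4, MeOH/THF, −20 °C then removes the sulfonyl group to give 22.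

3. Step 8. Facial control in the radical ring closure of the Z-olefin may be poor if the chair with the axial acetoxymethyl group does not dominate, or the tertiary radical may be reduced before it cyclises. The fallback sets the CH centre by cyclising the E isomer and corrects the carbinol afterwards; it sets out from geranyl acetate 25 and comes back at 15. Shi epoxidation of 25 with the enantiomeric, L-fructose-derived ketone catalyst gives (2E)-5-[(2S)-3,3-dimethyloxiran-2-yl]-3-methylpent-2-en-1-yl acetate F7. Cp2TiCl-mediated cyclisation as in step 8, now through the all-equatorial chair, gives the cis alcohol [(1R,3S)-3-hydroxy-2,2-dimethyl-6-methylidenecyclohexyl]methyl acetate F8. Dess–Martin oxidation gives [(1R)-2,2-dimethyl-6-methylidene-3-oxocyclohexyl]methyl acetate F9, whose CH centre is not enolisable. Corey–Bakshi–Shibata reduction ((S)-2-methyl-CBS-oxazaborolidine, catecholborane, toluene, −78 °C; reagent control with the quaternary carbon as the large group) should then deliver the R carbinol, which is 15.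

Further compounds
F1 | step 13 | (2S)-6-(methoxymethoxy)-2,8-dimethyl-2-(4-methylpent-3-en-1-yl)-3,4-dihydro-2H-chromene | CC(C)=CCC[C@@]1(C)CCc2cc(OCOC)cc(C)c2O1
F2 | step 13 | (2E)-5-[(2S)-6-(methoxymethoxy)-2,8-dimethyl-3,4-dihydro-2H-chromen-2-yl]-2-methylpent-2-en-1-ol | OC/C(C)=C/CC[C@@]1(C)CCc2cc(OCOC)cc(C)c2O1
F3 | step 13 | (2S)-2-[(3E)-5-bromo-4-methylpent-3-en-1-yl]-6-(methoxymethoxy)-2,8-dimethyl-3,4-dihydro-2H-chromene | BrC/C(C)=C/CC[C@@]1(C)CCc2cc(OCOC)cc(C)c2O1
F4 | step 12 | tert-butyl{[(1R,3R)-2,2-dimethyl-4-methylidene-3-(phenylsulfonylmethyl)cyclohexyl]oxy}dimethylsilane | C=C1CC[C@@H](O[Si](C)(C)C(C)(C)C)C(C)(C)[C@@H]1CS(=O)(=O)c1ccccc1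
F5 | step 12 | (3S,6E)-1-[2-bromo-5-(methoxymethoxy)-3-methylphenyl]-9-[(1R,3R)-3-{[tert-butyl(dimethyl)silyl]oxy}-2,2-dimethyl-6-methylidenecyclohexyl]-3,7-dimethyl-9-(phenylsulfonyl)non-6-en-3-ol | C=C1CC[C@@H](O[Si](C)(C)C(C)(C)C)C(C)(C)[C@@H]1C(C/C(C)=C/CC[C@](C)(O)CCc1cc(OCOC)cc(C)c1Br)S(=O)(=O)c1ccccc1
F6 | step 12 | 1-(phenylsulfonyl) derivative of 22, sulfonyl group on the side-chain carbon attached to ring A | C=C1CC[C@@H](O[Si](C)(C)C(C)(C)C)C(C)(C)[C@@H]1C(C/C(C)=C/CC[C@@]1(C)CCc2cc(OCOC)cc(C)c2O1)S(=O)(=O)c1ccccc1
F7 | step 8 | (2E)-5-[(2S)-3,3-dimethyloxiran-2-yl]-3-methylpent-2-en-1-yl acetate | CC1(C)O[C@H]1CC/C(C)=C/COC(C)=O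
F8 | step 8 | [(1R,3S)-3-hydroxy-2,2-dimethyl-6-methylidenecyclohexyl]methyl acetate | C=C1CC[C@H](O)C(C)(C)[C@@H]1COC(C)=O
F9 | step 8 | [(1R)-2,2-dimethyl-6-methylidene-3-oxocyclohexyl]methyl acetate | C=C1CCC(=O)C(C)(C)[C@@H]1COC(C)=O
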